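## Structural features

The target (C42H30O24, no stereocentre) is a linear heptameric phlorotannin in which seven benzene rings, lettered A to G from the 2,4,6-trihydroxyphenyl end, are joined only by six diaryl ether oxygens and carry eighteen free hydroxyls. The ring atoms are labelled as follows: A1 is the ether carbon of ring A (OH at A2, A4, A6); B1 carries O–A and B4 carries O–C (OH at B3, B5); C1 carries O–B and C6 carries O–D (OH at C3 to C5, H at C2); D1 carries O–C and D5 carries O–E (OH at D3, D4; H at D2, D6); E1 carries O–D and E6 carries O–F (OH at E3 to E5); F1 carries O–E and F4 carries O–G (OH at F3, F5); G1 carries O–F (OH at G3 to G5). Rings A, B, D, F and G are 1,2,3,5-tetraoxygenated, whereas rings C and E are pentaoxygenated and each bears two vicinal aryloxy groups. Five of the six ether oxygens sit at a carbon flanked by two oxygenated carbons (A1, B4, C6, E6, F4), so nearly every C(aryl)–O bond is crowded and joins two very electron-rich rings. Ring D is the junction of two trimeric halves: it carries two different bulky aryloxy groups meta to each other (D1, D5) and a vicinal diol (D3, D4), and in any coupling scheme it would have to serve twice as the aryl halide partner, at differentiated positions, late, and on the largest fragments, which is the real difficulty. The free polyphenol (pyrogallol and catechol units) is sensitive to air and base, so every hydroxyl except the one created by the key step stays masked as a methyl ether until the last step, and the aryl ethynyl ethers and the alkoxycyclobutenone on the way are sensitive to heat and acid. The key step exploits the pattern D2(H)–D1(OAr)–D6(H)–D5(OAr) next to the vicinal pair D3/D4: D1–D2 and D5–D6 are each the two carbons of an aryl ethynyl ether, D3–D4 are the two carbons of methoxyketene, and the meta relation of the D3 hydroxyl to the D1 aryloxy group is the signature of a cyclobutenone/alkynyl ether benzannulation.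

## Logic of the disconnections

In one sentence: ring D is not coupled to its neighbours but built between them, by Danheiser benzannulation of 31 with 15.

37 to 36. The seventeen O–CH3 bonds are cut. Methyl ethers make every building block an article of commerce and tolerate all later conditions. The forward step must cleave every alkyl aryl ether and no diaryl ether.

36 to 31 + 15 (key). Ring D is opened at D2–D3 and D1–D6; the D3–D4 bond, present in 31, is broken and re-formed during the cascade. This is the convergence point. The cut gives two trimeric halves of similar size and removes both C–O bond formations at ring D, and with them the need for a differentiated ring D dihalide. The forward step must unite the ketene and the alkyne with one regiochemistry and must run at a temperature both partners survive.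

31 to 28 + 29. The four-membered ring is cut at D3–D6 and D4–D5. D3 and D4 then come from 29 through 30, and D5–D6 from the alkyne of 28. The forward (2+2) step must outrun ketene dimerisation and must place the aryloxy group at C3 and methoxy at C4.

28 to 25 to 24. The O–C(sp) bond at E1 is cut, and the two alkyne carbons are traced back to a two-carbon chloroalkene reagent. The crowded aryl–O–aryl bond D5–O–E1 thus becomes a phenol O-vinylation by a small electrophile, which is insensitive to arene electronics. The forward steps need clean elimination and chlorine–lithium exchange without ring metalation.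

24 to 22 to 20 + 21. The E6–O bond is cut and the E1 hydroxyl is traced back to a formyl group. That formyl group first activates the neighbouring C–Br bond of 21 and then becomes the phenol. The coupling must work at a bromide flanked on both sides.

20 to 18 to 16 + 17. The F4–O bond is cut and the F1 hydroxyl is traced back to the para formyl group of 17, by the same activate-then-oxidise logic. Both partners are commercial.

15 to 12 to 11. The O–C(sp) bond at C6 is cut, as for 28. The most hindered phenol oxygen of the route (flanked by OMe and OAr) then only has to add to a linear two-carbon electrophile.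

11 to 9 to 5 + 8, and 8 to 6. The C1–O bond of ring C is cut and the C6 hydroxyl is traced back to the ortho formyl group of 8. Cutting the formyl C–C bond of 8 leads to symmetric 6, in which only one kind of ring position is free.

5 to 3 to 1 + 2. The B1–O bond is cut and the B4 hydroxyl is traced back to the para formyl group of 2. The hindered phenol 1 is the nucleophile and the unhindered, formyl-activated bromide the electrophile.

## Other disconnections considered

Alternative 1: all six C(aryl)–O bonds by copper-mediated coupling, with ring D brought in as 5-bromo-1-iodo-2,3-dimethoxybenzene A1; this is the first plan that comes to mind. In the forward direction phenol 24 is coupled at the iodide to give bromide A2, phenol 11 is coupled at the bromide to give the octadecamethyl ether A3, and demethylation follows. The two bonds at ring D would be made last, on the largest fragments, at an unactivated and electron-rich dihalide with no carbonyl group to assist copper insertion; the second coupling uses the most hindered phenol of the route, and iodide/bromide discrimination on A1 is only kinetic. The chosen plan turns both bonds into O-vinylations and makes the fragment union a C–C bond construction.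

Alternative 2: aryne difunctionalisation of ring C, cutting C1–O and C6–O together. In the forward direction fluoride converts silyl triflate A4 into 3,4,5-trimethoxybenzyne A5, which is attacked by the phenoxide of 5 at C1 (remote from the flanking methoxy group), and the C6 carbanion is trapped by an iodine electrophile to give iodide A6. The regiochemistry is sound, but no electrophile delivers the second aryloxy group, so A6 would still need a C–O coupling at a carbon flanked on both sides; proton transfer to the aryl anion competes with iodination, A4 needs several steps, and the junction problem at ring D is untouched. Steps 4 and 5 already deliver the same pattern with a free C6 hydroxyl.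

Alternative 3: Moore-type squarate benzannulation of a pentaoxygenated ring (ring E). In the forward direction mixed squarate A7, made from phenol 20, takes up 1-methoxyethenyllithium A8 at the carbonyl not deactivated by the methoxy group, and adduct A9 then rearranges thermally (4π opening, 6π closure) to hydroquinone A10. This builds a ring whose substitution is already bought with 21, leaves two free hydroxyls (E1 and E4) to be told apart before the ethynyl ether can be made, and does nothing for the convergence at ring D. It costs more steps than the coupling/oxidation pair of steps 10 and 11.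

Key step: step 15

Assumption: compounds 1, 2, 6, 16, 17, 21 and 29 and the reagent trichloroethylene are taken as articles of commerce; the sp3 centres of 7, 31, 33 and 35 are racemic and vanish before the target.

Abbreviations: Ar(C) = 6-[2,6-dimethoxy-4-(2,4,6-trimethoxyphenoxy)phenoxy]-2,3,4-trimethoxyphenyl (rings A–B–C, bonded through C6). Ar(E) = 2-[3,5-dimethoxy-4-(3,4,5-trimethoxyphenoxy)phenoxy]-3,4,5-trimethoxyphenyl (rings G–F–E, bonded through E1).

## Steps

Step 1
Reactants: 1 phenol 2,4,6-trimethoxyphenol; 2 bromide 4-bromo-2,6-dimethoxybenzaldehyde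
Product: 3 aldehyde 2,6-dimethoxy-4-(2,4,6-trimethoxyphenoxy)benzaldehyde
Conditions: CuI (10 mol %), picolinic acid (20 mol %), K3PO4, DMSO, 90 °C, argon
Reagents that add atoms: none
Why: Ullmann ether synthesis; the para formyl group activates the C–Br bond of 2 towards monovalent copper, the bromide carbon has only hydrogen neighbours, and the picolinate ligand suits phenols with two ortho substituents such as 1.

Step 2
Reactants: 3 aldehyde 2,6-dimethoxy-4-(2,4,6-trimethoxyphenoxy)benzaldehyde
Product: 5 phenol 2,6-dimethoxy-4-(2,4,6-trimethoxyphenoxy)phenol, via aryl formate 4 (not isolated)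
Conditions: mCPBA, CH2Cl2, 0 °C to rt; aqueous wash; then K2CO3 (cat.), MeOH, rt
Reagents that add atoms: mCPBA (3-chloroperoxybenzoic acid), OOC(=O)c1cccc(Cl)c1
Why: Dakin-type Baeyer–Villiger oxidation; the aryl group, enriched by two ortho methoxy groups and the para aryloxy group, should migrate in preference to hydrogen to give formate 4, and methanolysis frees the phenol only after the peracid has been removed.

Step 3
Reactants: 6 bromide 5-bromo-1,2,3-trimethoxybenzene
Product: 8 aldehyde 6-bromo-2,3,4-trimethoxybenzaldehyde, via chloro ether 7 (not isolated)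
Conditions: Cl2CHOMe, TiCl4, CH2Cl2, −10 to 0 °C; then ice-water
Reagents that add atoms: dichloromethyl methyl ether, COC(Cl)Cl; water, O
Why: Rieche formylation; the only free positions of 6 are the two equivalent carbons between bromine and methoxy, each para to a methoxy group, so only one aldehyde can form, and hydrolysis of 7 on work-up gives 8.

Step 4
Reactants: 5 phenol 2,6-dimethoxy-4-(2,4,6-trimethoxyphenoxy)phenol; 8 aldehyde 6-bromo-2,3,4-trimethoxybenzaldehyde
Product: 9 aldehyde 6-[2,6-dimethoxy-4-(2,4,6-trimethoxyphenoxy)phenoxy]-2,3,4-trimethoxybenzaldehyde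
Conditions: CuI (20 mol %), picolinic acid (40 mol %), K3PO4, DMSO, 100 °C, argon
Reagents that add atoms: none
Why: Ullmann ether synthesis assisted by the ortho formyl group of 8, which speeds copper insertion into the neighbouring C–Br bond; the ligand tolerates the doubly ortho-substituted phenol 5.

Step 5
Reactants: 9 aldehyde 6-[2,6-dimethoxy-4-(2,4,6-trimethoxyphenoxy)phenoxy]-2,3,4-trimethoxybenzaldehyde
Product: 11 phenol 6-[2,6-dimethoxy-4-(2,4,6-trimethoxyphenoxy)phenoxy]-2,3,4-trimethoxyphenol (Ar(C)–OH), via aryl formate 10 (not isolated)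
Conditions: mCPBA, CH2Cl2, 0 °C to rt; aqueous wash; then K2CO3 (cat.), MeOH, rt
Reagents that add atoms: mCPBA (3-chloroperoxybenzoic acid), OOC(=O)c1cccc(Cl)c1
Why: Dakin-type Baeyer–Villiger oxidation; the migrating ring C carbon has ortho aryloxy, ortho methoxy and para methoxy donors, so aryl migration to formate 10 should be strongly favoured, and methanolysis frees the C6 hydroxyl.

Step 6
Reactants: 11 phenol Ar(C)–OH
Product: 12 (E)-1,2-dichloroethenyl ether Ar(C)–O–C(Cl)=CHCl
Conditions: Cl2C=CHCl (1.5 equiv), K2CO3, DMF, 70 °C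
Reagents that add atoms: trichloroethylene, ClC=C(Cl)Cl
Why: O-Dichlorovinylation of a phenol; the base turns trichloroethylene into dichloroacetylene in the flask, to which the phenoxide of 11 adds in anti fashion (addition then protonation), which sets the E geometry. The small linear electrophile is indifferent to the crowding around the C6 oxygen.

Step 7
Reactants: 12 (E)-1,2-dichloroethenyl ether Ar(C)–O–C(Cl)=CHCl
Product: 15 aryl ethynyl ether Ar(C)–O–C≡CH, via chloroethynyl ether 13 (not isolated), via lithium acetylide 14 (not isolated)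
Conditions: n-BuLi (2.5 equiv), THF, −78 to −40 °C; then H2O, −78 °C; used at once as a cold solution
Reagents that add atoms: none
Why: Dichlorovinyl ether route to alkynyl ethers; deprotonation and β-elimination of chloride give 13, chlorine–lithium exchange gives acetylide 14, and protonation gives the terminal alkynyl ether, which has no β-hydrogen and so cannot fragment by a retro-ene path.

Step 8
Reactants: 16 phenol 3,4,5-trimethoxyphenol; 17 bromide 4-bromo-3,5-dimethoxybenzaldehyde
Product: 18 aldehyde 3,5-dimethoxy-4-(3,4,5-trimethoxyphenoxy)benzaldehyde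
Conditions: CuI (10 mol %), picolinic acid (20 mol %), K3PO4, DMSO, 90 °C, argon
Reagents that add atoms: none
Why: Ullmann ether synthesis between an unhindered, electron-rich phenol and a bromide activated by its para formyl group; the two ortho methoxy groups of 17 are small and can assist copper by coordination.

Step 9
Reactants: 18 aldehyde 3,5-dimethoxy-4-(3,4,5-trimethoxyphenoxy)benzaldehyde
Product: 20 phenol 3,5-dimethoxy-4-(3,4,5-trimethoxyphenoxy)phenol, via aryl formate 19 (not isolated)
Conditions: mCPBA, CH2Cl2, 0 °C to rt; aqueous wash; then K2CO3 (cat.), MeOH, rt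
Reagents that add atoms: mCPBA (3-chloroperoxybenzoic acid), OOC(=O)c1cccc(Cl)c1
Why: Dakin-type Baeyer–Villiger oxidation; the para aryloxy group makes the aryl group the better migrating group, as in the oxidation of 3,4,5-trialkoxybenzaldehydes to the phenols.

Step 10
Reactants: 20 phenol 3,5-dimethoxy-4-(3,4,5-trimethoxyphenoxy)phenol; 21 bromide 2-bromo-3,4,5-trimethoxybenzaldehyde
Product: 22 aldehyde 2-[3,5-dimethoxy-4-(3,4,5-trimethoxyphenoxy)phenoxy]-3,4,5-trimethoxybenzaldehyde
Conditions: CuI (20 mol %), picolinic acid (40 mol %), K3PO4, DMSO, 100 °C, argon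
Reagents that add atoms: none
Why: Ullmann ether synthesis; the ortho formyl group of 21 activates the flanked C–Br bond, and the phenol partner 20 has no ortho substituent, so the crowding lies on one side only.

Step 11
Reactants: 22 aldehyde 2-[3,5-dimethoxy-4-(3,4,5-trimethoxyphenoxy)phenoxy]-3,4,5-trimethoxybenzaldehyde
Product: 24 phenol 2-[3,5-dimethoxy-4-(3,4,5-trimethoxyphenoxy)phenoxy]-3,4,5-trimethoxyphenol (Ar(E)–OH), via aryl formate 23 (not isolated)
Conditions: mCPBA, CH2Cl2, 0 °C to rt; aqueous wash; then K2CO3 (cat.), MeOH, rt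
Reagents that add atoms: mCPBA (3-chloroperoxybenzoic acid), OOC(=O)c1cccc(Cl)c1
Why: Dakin-type Baeyer–Villiger oxidation; the ortho aryloxy and para methoxy groups favour aryl migration to formate 23, and methanolysis frees the E1 hydroxyl.

Step 12
Reactants: 24 phenol Ar(E)–OH
Product: 25 (E)-1,2-dichloroethenyl ether Ar(E)–O–C(Cl)=CHCl
Conditions: Cl2C=CHCl (1.5 equiv), K2CO3, DMF, 70 °C
Reagents that add atoms: trichloroethylene, ClC=C(Cl)Cl
Why: O-Dichlorovinylation as in step 6; anti addition of the phenoxide of 24 to dichloroacetylene, formed in the flask from trichloroethylene and base, sets the E geometry.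

Step 13
Reactants: 25 (E)-1,2-dichloroethenyl ether Ar(E)–O–C(Cl)=CHCl
Product: 28 aryl ethynyl ether Ar(E)–O–C≡CH, via chloroethynyl ether 26 (not isolated), via lithium acetylide 27 (not isolated)
Conditions: n-BuLi (2.5 equiv), THF, −78 to −40 °C; then H2O, −78 °C; used at once as a cold solution
Reagents that add atoms: none
Why: As in step 7, β-elimination, chlorine–lithium exchange and protonation; vinylic deprotonation at −78 °C should be faster than metalation of the ring hydrogen at E2.

Step 14
Reactants: 28 aryl ethynyl ether Ar(E)–O–C≡CH; 29 methoxyacetyl chloride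
Product: 31 racemic cyclobutenone 3-[Ar(E)oxy]-4-methoxycyclobut-2-en-1-one, via methoxyketene 30 (not isolated)
Conditions: 29 added slowly, Et3N, CH2Cl2, 0 °C to rt
Reagents that add atoms: none
Why: Ketene–alkyne (2+2) cycloaddition; the nucleophilic terminal carbon of 28 bonds to the carbonyl carbon of ketene 30 and the oxygen-bearing carbon to its methoxy carbon, which puts aryloxy at C3 and methoxy at C4. The new sp3 centre is racemic and is lost on aromatisation.

Step 15
Reactants: 31 racemic cyclobutenone 3-[Ar(E)oxy]-4-methoxycyclobut-2-en-1-one; 15 aryl ethynyl ether Ar(C)–O–C≡CH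
Product: 36 phenol 5-[Ar(C)oxy]-3-[Ar(E)oxy]-2-methoxyphenol (ring D formed; only the D3 hydroxyl free), via vinylketene 32 (not isolated), via vinylcyclobutenone 33 (not isolated), via dienylketene 34 (not isolated), via cyclohexadienone 35 (not isolated)
Conditions: PhMe, 80 to 110 °C, sealed tube, argon; 15 in slight excess
Reagents that add atoms: none
Why: Danheiser benzannulation of a cyclobutenone with an alkynyl ether is the closest known reaction type, used here with aryloxy in place of alkoxy on both partners. Thermal conrotatory 4π opening of 31, eased by the C4 methoxy donor rotating outward, gives vinylketene 32. The ketene carbonyl carbon (future D3) is attacked by the nucleophilic terminal carbon of 15 (future D2) and the four-membered ring closes between the ketene α-carbon (D6) and the oxygen-bearing alkyne carbon (D1), a regiochemistry fixed by the polarisation of both partners, to give 33. A second 4π opening gives dienylketene 34; the opening is reversible, so the isomer with ketene and alkoxyvinyl arms cis is drained off. Ring D is then closed by a thermally allowed disrotatory 6π electrocyclisation between D3 and D4 to give dienone 35, and tautomerisation gives phenol 36. No stereocentre survives, since the sp3 carbons of 31, 33 and 35 all become aromatic. The step needs regioselectivity in the (2+2) union, which necessarily places the D3 hydroxyl meta to the D1 aryloxy group and the D4 methoxy group next to the D5 aryloxy group, and capture of 32 by 15 rather than by itself, which the excess of 15 and moderate concentration should favour.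

Step 16
Reactants: 36 phenol 5-[Ar(C)oxy]-3-[Ar(E)oxy]-2-methoxyphenol
Product: 37 target CNP0130704.0 (octadecahydroxy heptamer)
Conditions: BBr3 (large excess), CH2Cl2, −78 °C to rt; MeOH quench; degassed solvents, size-exclusion then reversed-phase purification under argon
Reagents that add atoms: none
Why: Lewis acid ether cleavage; BBr3 binds the alkyl aryl ether oxygens and bromide removes each methyl group by SN2, whereas the diaryl ether oxygens are poorly basic and offer no sp3 carbon, so the six aryl–O–aryl links should survive.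

## Compound list

1 | 2,4,6-trimethoxyphenol | COc1cc(OC)c(O)c(OC)c1 | starting material
2 | 4-bromo-2,6-dimethoxybenzaldehyde | COc1cc(Br)cc(OC)c1C=O | starting material
3 | 2,6-dimethoxy-4-(2,4,6-trimethoxyphenoxy)benzaldehyde | COc1cc(OC)c(Oc2cc(OC)c(C=O)c(OC)c2)c(OC)c1 | intermediate
4 | 2,6-dimethoxy-4-(2,4,6-trimethoxyphenoxy)phenyl formate (not isolated) | COc1cc(OC)c(Oc2cc(OC)c(OC=O)c(OC)c2)c(OC)c1 | intermediate
5 | 2,6-dimethoxy-4-(2,4,6-trimethoxyphenoxy)phenol | COc1cc(OC)c(Oc2cc(OC)c(O)c(OC)c2)c(OC)c1 | intermediate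
6 | 5-bromo-1,2,3-trimethoxybenzene | COc1cc(Br)cc(OC)c1OC | starting material
7 | racemic 1-bromo-2-[chloro(methoxy)methyl]-3,4,5-trimethoxybenzene (not isolated) | COC(Cl)c1c(Br)cc(OC)c(OC)c1OC | intermediate
8 | 6-bromo-2,3,4-trimethoxybenzaldehyde | COc1cc(Br)c(C=O)c(OC)c1OC | intermediate
9 | 6-[2,6-dimethoxy-4-(2,4,6-trimethoxyphenoxy)phenoxy]-2,3,4-trimethoxybenzaldehyde | COc1cc(OC)c(Oc2cc(OC)c(Oc3cc(OC)c(OC)c(OC)c3C=O)c(OC)c2)c(OC)c1 | intermediate
10 | 6-[2,6-dimethoxy-4-(2,4,6-trimethoxyphenoxy)phenoxy]-2,3,4-trimethoxyphenyl formate (not isolated) | COc1cc(OC)c(Oc2cc(OC)c(Oc3cc(OC)c(OC)c(OC)c3OC=O)c(OC)c2)c(OC)c1 | intermediate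
11 | 6-[2,6-dimethoxy-4-(2,4,6-trimethoxyphenoxy)phenoxy]-2,3,4-trimethoxyphenol, Ar(C)–OH | COc1cc(OC)c(Oc2cc(OC)c(Oc3cc(OC)c(OC)c(OC)c3O)c(OC)c2)c(OC)c1 | intermediate
12 | (E)-1,2-dichloroethenyl ether of 11, Ar(C)–O–C(Cl)=CHCl | COc1cc(OC)c(Oc2cc(OC)c(Oc3cc(OC)c(OC)c(OC)c3O/C(Cl)=C\Cl)c(OC)c2)c(OC)c1 | intermediate
13 | chloroethynyl ether Ar(C)–O–C≡C–Cl (not isolated) | COc1cc(OC)c(Oc2cc(OC)c(Oc3cc(OC)c(OC)c(OC)c3OC#CCl)c(OC)c2)c(OC)c1 | intermediate
14 | lithium acetylide Ar(C)–O–C≡C–Li (not isolated) | COc1cc(OC)c(Oc2cc(OC)c(Oc3cc(OC)c(OC)c(OC)c3OC#C[Li])c(OC)c2)c(OC)c1 | intermediate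
15 | ethynyl ether Ar(C)–O–C≡CH, 1-(ethynyloxy)-6-[2,6-dimethoxy-4-(2,4,6-trimethoxyphenoxy)phenoxy]-2,3,4-trimethoxybenzene | COc1cc(OC)c(Oc2cc(OC)c(Oc3cc(OC)c(OC)c(OC)c3OC#C)c(OC)c2)c(OC)c1 | intermediate
16 | 3,4,5-trimethoxyphenol | COc1cc(O)cc(OC)c1OC | starting material
17 | 4-bromo-3,5-dimethoxybenzaldehyde | COc1cc(C=O)cc(OC)c1Br | starting material
18 | 3,5-dimethoxy-4-(3,4,5-trimethoxyphenoxy)benzaldehyde | COc1cc(Oc2c(OC)cc(C=O)cc2OC)cc(OC)c1OC | intermediate
19 | 3,5-dimethoxy-4-(3,4,5-trimethoxyphenoxy)phenyl formate (not isolated) | COc1cc(Oc2c(OC)cc(OC=O)cc2OC)cc(OC)c1OC | intermediate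
20 | 3,5-dimethoxy-4-(3,4,5-trimethoxyphenoxy)phenol | COc1cc(Oc2c(OC)cc(O)cc2OC)cc(OC)c1OC | intermediate
21 | 2-bromo-3,4,5-trimethoxybenzaldehyde | COc1cc(C=O)c(Br)c(OC)c1OC | starting material
22 | 2-[3,5-dimethoxy-4-(3,4,5-trimethoxyphenoxy)phenoxy]-3,4,5-trimethoxybenzaldehyde | COc1cc(Oc2c(OC)cc(Oc3c(C=O)cc(OC)c(OC)c3OC)cc2OC)cc(OC)c1OC | intermediate
23 | 2-[3,5-dimethoxy-4-(3,4,5-trimethoxyphenoxy)phenoxy]-3,4,5-trimethoxyphenyl formate (not isolated) | COc1cc(Oc2c(OC)cc(Oc3c(OC=O)cc(OC)c(OC)c3OC)cc2OC)cc(OC)c1OC | intermediate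
24 | 2-[3,5-dimethoxy-4-(3,4,5-trimethoxyphenoxy)phenoxy]-3,4,5-trimethoxyphenol, Ar(E)–OH | COc1cc(Oc2c(OC)cc(Oc3c(O)cc(OC)c(OC)c3OC)cc2OC)cc(OC)c1OC | intermediate
25 | (E)-1,2-dichloroethenyl ether of 24, Ar(E)–O–C(Cl)=CHCl | COc1cc(Oc2c(OC)cc(Oc3c(O/C(Cl)=C\Cl)cc(OC)c(OC)c3OC)cc2OC)cc(OC)c1OC | intermediate
26 | chloroethynyl ether Ar(E)–O–C≡C–Cl (not isolated) | COc1cc(Oc2c(OC)cc(Oc3c(OC#CCl)cc(OC)c(OC)c3OC)cc2OC)cc(OC)c1OC | intermediate
27 | lithium acetylide Ar(E)–O–C≡C–Li (not isolated) | COc1cc(Oc2c(OC)cc(Oc3c(OC#C[Li])cc(OC)c(OC)c3OC)cc2OC)cc(OC)c1OC | intermediate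
28 | ethynyl ether Ar(E)–O–C≡CH, 1-(ethynyloxy)-2-[3,5-dimethoxy-4-(3,4,5-trimethoxyphenoxy)phenoxy]-3,4,5-trimethoxybenzene | COc1cc(Oc2c(OC)cc(Oc3c(OC#C)cc(OC)c(OC)c3OC)cc2OC)cc(OC)c1OC | intermediate
29 | methoxyacetyl chloride | COCC(Cl)=O | starting material
30 | methoxyketene (not isolated) | COC=C=O | intermediate
31 | racemic 3-[Ar(E)oxy]-4-methoxycyclobut-2-en-1-one | COc1cc(Oc2c(OC)cc(Oc3c(OC4=CC(=O)C4OC)cc(OC)c(OC)c3OC)cc2OC)cc(OC)c1OC | intermediate
32 | (3Z)-3-[Ar(E)oxy]-4-methoxybuta-1,3-dien-1-one, vinylketene (not isolated) | COc1cc(Oc2c(OC)cc(Oc3c(O/C(C=C=O)=C\OC)cc(OC)c(OC)c3OC)cc2OC)cc(OC)c1OC | intermediate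
33 | racemic 3-[Ar(C)oxy]-4-{(Z)-1-[Ar(E)oxy]-2-methoxyethenyl}cyclobut-2-en-1-one (not isolated) | COc1cc(Oc2c(OC)cc(Oc3c(O/C(=C\OC)C4C(=O)C=C4Oc5c(OC)c(OC)c(OC)cc5Oc6c(OC)cc(Oc7c(OC)cc(OC)cc7OC)cc6OC)cc(OC)c(OC)c3OC)cc2OC)cc(OC)c1OC | intermediate
34 | (3E,5Z)-3-[Ar(C)oxy]-5-[Ar(E)oxy]-6-methoxyhexa-1,3,5-trien-1-one, dienylketene (not isolated) | COc1cc(Oc2c(OC)cc(Oc3c(O/C(=C\OC)/C=C(\C=C=O)Oc5c(OC)c(OC)c(OC)cc5Oc6c(OC)cc(Oc7c(OC)cc(OC)cc7OC)cc6OC)cc(OC)c(OC)c3OC)cc2OC)cc(OC)c1OC | intermediate
35 | racemic 3-[Ar(C)oxy]-5-[Ar(E)oxy]-6-methoxycyclohexa-2,4-dien-1-one (not isolated) | COc1cc(Oc2c(OC)cc(Oc3c(OC4=CC(Oc5c(OC)c(OC)c(OC)cc5Oc6c(OC)cc(Oc7c(OC)cc(OC)cc7OC)cc6OC)=CC(=O)C4OC)cc(OC)c(OC)c3OC)cc2OC)cc(OC)c1OC | intermediate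
36 | 5-[Ar(C)oxy]-3-[Ar(E)oxy]-2-methoxyphenol (heptadecamethyl ether of the target, D3 hydroxyl free) | COc1cc(OC)c(Oc2cc(OC)c(Oc3cc(OC)c(OC)c(OC)c3Oc3cc(O)c(OC)c(Oc4cc(OC)c(OC)c(OC)c4Oc4cc(OC)c(Oc5cc(OC)c(OC)c(OC)c5)c(OC)c4)c3)c(OC)c2)c(OC)c1 | intermediate
37 | CNP0130704.0, heptameric phlorotannin with eighteen free hydroxyls | Oc1cc(O)c(Oc2cc(O)c(Oc3cc(O)c(O)c(O)c3Oc3cc(O)c(O)c(Oc4cc(O)c(O)c(O)c4Oc4cc(O)c(Oc5cc(O)c(O)c(O)c5)c(O)c4)c3)c(O)c2)c(O)c1 | target

## Step count and uncertain steps

Total step count: 16. Longest linear sequence: 9 steps (steps 8 to 16, from 16 and 17). The other branch has 8 steps (1, 2, 4 to 7, 15, 16), with step 3 feeding step 4.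

Least certain steps:

Step 15 (key). Ketene 32 may be consumed unproductively, by self-reaction or by acylating the newly formed phenol, faster than the hindered and only moderately nucleophilic alkynyl ether 15 captures it; 15 may also oligomerise thermally. The fallback sets out from 24 and 11 and returns at 37: ring D is brought in as a formyl-activated dihalide and both ethers are made by substitution. Phenol 24 displaces the fluoride ortho to the formyl group of commercial 4-bromo-2-fluoro-6-methoxybenzaldehyde F1 (K2CO3, DMF, 80 °C) to give bromo aldehyde F2. Copper-mediated coupling of F2 with phenol 11 at the para bromide (CuI, picolinic acid, K3PO4, DMSO) gives heptamer aldehyde F3. Peracid oxidation gives formate F4, and methanolysis gives phenol F5, the D4-hydroxy/D3-methoxy isomer of 36. BBr3 then gives 37.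

Step 14. Dimerisation of methoxyketene 30 may outpace the (2+2) addition to the bulky alkynyl ether 28, and the vinylogous ester of 31 may be hydrolysed during purification. The fallback sets out from 24 and returns at 36 through 32: the same vinylketene is made by a photochemical Wolff rearrangement instead. Phenol 24 is alkylated with methyl bromoacetate to give aryloxyacetate F6. Formylation (HCO2Me, NaH) gives hydroxymethylene ester F7, and O-methylation (Me2SO4, K2CO3) gives β-methoxyacrylate F8. Saponification gives acid F9, oxalyl chloride gives acid chloride F10, and CH2N2 gives diazo ketone F11. Irradiation of F11 in the presence of 15, followed by warming, generates 32 and carries on to 36.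

Step 7 (and step 13 by analogy). Ring metalation by n-BuLi may compete with the elimination, and the terminal aryl ethynyl ether may oligomerise on concentration or storage. The fallback sets out from 12 and returns at 36: the alkyne is carried in silyl-capped form through the benzannulation. Acetylide 14, generated from 12 as in step 7, is quenched with Me3SiCl to give the stable silylalkynyl ether F12. F12 is heated with 31 to give the D2-silylated phenol F13; the silyl group sits on the nucleophilic alkyne carbon, so the regiochemistry is unchanged. Ipso-protodesilylation (CF3CO2H, CH2Cl2, 0 °C) gives 36.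

Step 16. Cleavage of the seventeen methyl ethers may stay incomplete and leave partly methylated mixtures, and the free polyphenol may degrade oxidatively during isolation. The fallback sets out from 36 and returns at 37: the product is isolated in protected form. The crude product of the BBr3 reaction is acetylated (Ac2O, pyridine) to the octadecaacetate F14, which is stable and can be purified on silica. Acid-catalysed methanolysis of pure F14 in degassed MeOH under argon releases 37, leaving only volatile by-products.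

## Further compounds

F1 | step 15 | 4-bromo-2-fluoro-6-methoxybenzaldehyde | COc1cc(Br)cc(F)c1C=O
F2 | step 15 | 4-bromo-2-[Ar(E)oxy]-6-methoxybenzaldehyde | COc1cc(Oc2c(OC)cc(Oc3c(Oc4cc(Br)cc(OC)c4C=O)cc(OC)c(OC)c3OC)cc2OC)cc(OC)c1OC
F3 | step 15 | 4-[Ar(C)oxy]-2-[Ar(E)oxy]-6-methoxybenzaldehyde | COc1cc(OC)c(Oc2cc(OC)c(Oc3cc(OC)c(OC)c(OC)c3Oc3cc(OC)c(C=O)c(Oc4cc(OC)c(OC)c(OC)c4Oc4cc(OC)c(Oc5cc(OC)c(OC)c(OC)c5)c(OC)c4)c3)c(OC)c2)c(OC)c1
F4 | step 15 | 4-[Ar(C)oxy]-2-[Ar(E)oxy]-6-methoxyphenyl formate | COc1cc(OC)c(Oc2cc(OC)c(Oc3cc(OC)c(OC)c(OC)c3Oc3cc(OC)c(OC=O)c(Oc4cc(OC)c(OC)c(OC)c4Oc4cc(OC)c(Oc5cc(OC)c(OC)c(OC)c5)c(OC)c4)c3)c(OC)c2)c(OC)c1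
F5 | step 15 | 4-[Ar(C)oxy]-2-[Ar(E)oxy]-6-methoxyphenol | COc1cc(OC)c(Oc2cc(OC)c(Oc3cc(OC)c(OC)c(OC)c3Oc3cc(OC)c(O)c(Oc4cc(OC)c(OC)c(OC)c4Oc4cc(OC)c(Oc5cc(OC)c(OC)c(OC)c5)c(OC)c4)c3)c(OC)c2)c(OC)c1
F6 | step 14 | methyl 2-[Ar(E)oxy]acetate | COc1cc(Oc2c(OC)cc(Oc3c(OCC(=O)OC)cc(OC)c(OC)c3OC)cc2OC)cc(OC)c1OC
F7 | step 14 | methyl 2-[Ar(E)oxy]-3-hydroxyprop-2-enoate | COc1cc(Oc2c(OC)cc(Oc3c(OC(=CO)C(=O)OC)cc(OC)c(OC)c3OC)cc2OC)cc(OC)c1OC
F8 | step 14 | methyl (Z)-2-[Ar(E)oxy]-3-methoxyprop-2-enoate | COc1cc(Oc2c(OC)cc(Oc3c(O/C(C(=O)OC)=C\OC)cc(OC)c(OC)c3OC)cc2OC)cc(OC)c1OC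
F9 | step 14 | (Z)-2-[Ar(E)oxy]-3-methoxyprop-2-enoic acid | COc1cc(Oc2c(OC)cc(Oc3c(O/C(C(=O)O)=C\OC)cc(OC)c(OC)c3OC)cc2OC)cc(OC)c1OC
F10 | step 14 | (Z)-2-[Ar(E)oxy]-3-methoxyprop-2-enoyl chloride | COc1cc(Oc2c(OC)cc(Oc3c(O/C(C(Cl)=O)=C\OC)cc(OC)c(OC)c3OC)cc2OC)cc(OC)c1OC
F11 | step 14 | (Z)-1-diazo-3-[Ar(E)oxy]-4-methoxybut-3-en-2-one | COc1cc(Oc2c(OC)cc(Oc3c(O/C(C(=O)C=[N+]=[N-])=C\OC)cc(OC)c(OC)c3OC)cc2OC)cc(OC)c1OC
F12 | step 7 | silylalkynyl ether Ar(C)–O–C≡C–SiMe3 | COc1cc(OC)c(Oc2cc(OC)c(Oc3cc(OC)c(OC)c(OC)c3OC#C[Si](C)(C)C)c(OC)c2)c(OC)c1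
F13 | step 7 | 3-[Ar(C)oxy]-5-[Ar(E)oxy]-6-methoxy-2-(trimethylsilyl)phenol | COc1cc(OC)c(Oc2cc(OC)c(Oc3cc(OC)c(OC)c(OC)c3Oc3c([Si](C)(C)C)c(O)c(OC)c(Oc4cc(OC)c(OC)c(OC)c4Oc4cc(OC)c(Oc5cc(OC)c(OC)c(OC)c5)c(OC)c4)c3)c(OC)c2)c(OC)c1
F14 | step 16 | octadecaacetate of 37 | CC(=O)Oc1cc(OC(C)=O)c(Oc2cc(OC(C)=O)c(Oc3cc(OC(C)=O)c(OC(C)=O)c(OC(C)=O)c3Oc3cc(OC(C)=O)c(OC(C)=O)c(Oc4cc(OC(C)=O)c(OC(C)=O)c(OC(C)=O)c4Oc4cc(OC(C)=O)c(Oc5cc(OC(C)=O)c(OC(C)=O)c(OC(C)=O)c5)c(OC(C)=O)c4)c3)c(OC(C)=O)c2)c(OC(C)=O)c1
A1 | alternative 1 | 5-bromo-1-iodo-2,3-dimethoxybenzene | COc1cc(Br)cc(I)c1OC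
A2 | alternative 1 | 5-bromo-1-[Ar(E)oxy]-2,3-dimethoxybenzene | COc1cc(Oc2c(OC)cc(Oc3c(Oc4cc(Br)cc(OC)c4OC)cc(OC)c(OC)c3OC)cc2OC)cc(OC)c1OC
A3 | alternative 1 | octadecamethyl ether of 37 | COc1cc(OC)c(Oc2cc(OC)c(Oc3cc(OC)c(OC)c(OC)c3Oc3cc(OC)c(OC)c(Oc4cc(OC)c(OC)c(OC)c4Oc4cc(OC)c(Oc5cc(OC)c(OC)c(OC)c5)c(OC)c4)c3)c(OC)c2)c(OC)c1
A4 | alternative 2 | 3,4,5-trimethoxy-2-(trimethylsilyl)phenyl trifluoromethanesulfonate | COc1cc(OS(=O)(=O)C(F)(F)F)c([Si](C)(C)C)c(OC)c1OC
A5 | alternative 2 | 1,2-didehydro-3,4,5-trimethoxybenzene (3,4,5-trimethoxybenzyne) | COC1=C(OC)C(OC)=CC#C1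
A6 | alternative 2 | 1-[2,6-dimethoxy-4-(2,4,6-trimethoxyphenoxy)phenoxy]-2-iodo-3,4,5-trimethoxybenzene | COc1cc(OC)c(Oc2cc(OC)c(Oc3cc(OC)c(OC)c(OC)c3I)c(OC)c2)c(OC)c1
A7 | alternative 3 | 3-[3,5-dimethoxy-4-(3,4,5-trimethoxyphenoxy)phenoxy]-4-methoxycyclobut-3-ene-1,2-dione | COC1=C(Oc2cc(OC)c(Oc3cc(OC)c(OC)c(OC)c3)c(OC)c2)C(=O)C1=O
A8 | alternative 3 | 1-methoxyethenyllithium | [Li]C(=C)OC
A9 | alternative 3 | racemic 2-[3,5-dimethoxy-4-(3,4,5-trimethoxyphenoxy)phenoxy]-4-hydroxy-3-methoxy-4-(1-methoxyethenyl)cyclobut-2-en-1-one | COC(=C)C1(O)C(OC)=C(Oc2cc(OC)c(Oc3cc(OC)c(OC)c(OC)c3)c(OC)c2)C1=O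
A10 | alternative 3 | 2-[3,5-dimethoxy-4-(3,4,5-trimethoxyphenoxy)phenoxy]-3,5-dimethoxybenzene-1,4-diol | COc1cc(O)c(Oc2cc(OC)c(Oc3cc(OC)c(OC)c(OC)c3)c(OC)c2)c(OC)c1O
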